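| flask | E | temperature | remark | time |
|---|---|---|---|---|
| Monday's | 0.025 M | 54 °C | run made earlier |  |
| Wednesday's | 0.038 M | 95 °C | run made earlier |  |
| north | 0.050 M | 110 °C |  | 5.0 h |
| north-west | 0.050 M | 85 °C |  | 5.0 h |
| east | 0.050 M | 35 °C |  | 5.0 h |
| south-east | 0.050 M | 60 °C |  | 5.0 h |

| run | time / h | J / % | Z / % |
|---|---|---|---|
| Monday's | 6.00 | 3 | 75 |
| Monday's | 12.0 | 2 | 93 |
| Monday's | 20.0 | 2 | 93 |
| Monday's | 40.0 | 1 | 95 |
| Monday's | 72.0 | 0 | 96 |
| Wednesday's | 2.00 | 9 | 87 |
| Wednesday's | 4.00 | 11 | 85 |
| Wednesday's | 6.00 | 9 | 83 |
| Wednesday's | 8.00 | 10 | 86 |
| Wednesday's | 10.0 | 9 | 82 |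

(scatter of a reading: 1.5 percentage points)

- which flask leads in share of J in all that became J or Z ("all alike" within 1.5 percentage points) (north / north-west / east / south-east / all alike)
- share of J in all that became J or Z, north
- share of J in all that became J or Z, north-west
- share of J in all that became J or Z, east
- share of J in all that became J or Z, south-east

- a species is counted by the E in it: one Z counts as two
- the analysis behind the earlier runs scatters by 1.5 percentage points, standard deviation

Two runs cannot separate charge from temperature, because Monday's flask and Wednesday's flask differ in both, so I bracket the question with two versions I can solve in the head. In the first, J is a fixed share of what has reacted, and the charge does not enter: this is the zero of the scale. In the second, the making and the using up of J both go in step with E, so J holds a fixed concentration at a given temperature, and its percentage is that concentration over the charge.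

Monday's J does not climb while Z goes from 75 % to 93 %, so I commit to the second end, though that evidence is weak. Monday's J falls by twice the scatter, and I take that fall as scatter. The means of the 5 readings then give 0.400 mM on Monday and 3.65 mM on Wednesday.

Taking the logarithm as straight in temperature, I get for south-east a standing level of J, the concentration at which J is made as fast as it is used up (a quasi-steady state), of 0.553 mM. If E is used up in south-east by the asked time, and J and Z together stand at 96.0 % of the charge, as Monday's last reading has them, that is a share near 1.15 %. For north the same line, on the same supposition, gives a share of 17.1 %.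

The forecast reasons otherwise: “The two runs suggest that J and Z interconvert”. It names north as leader, with 20 % for north, 5.5 % for north-west, 3.5 % for east and 3 % for south-east, and its figures for north and south-east are above mine .

North gives 13.1 %, north-west 4.58 %, east 3.38 % and south-east 1.48 %, so north leads, with north below the forecast's figure and mine.

    E + 2 J → 3 J (k = 0.175 /M²/s, Ea = 55.0 kJ/mol)
    E → J (k = 2.99 × 10⁻⁶ /s, Ea = 108 kJ/mol)
    E + J → Z (k = 0.0179 /M/s, Ea = 61.0 kJ/mol)
    E → D (k = 1.38 × 10⁻⁷ /s, Ea = 119 kJ/mol)
    (constants at 35 °C)

In south-east J stays at 1.33 % of the charge from 2.50 h to 5.00 h while E falls from 27.1 % to 7.23 %, and at the end J is made 1.00 times as fast as it is used up, each step taken net. My standing level of 0.553 mM stands against 0.665 mM in south-east, and the neighbour flask, south-east with 0.013 M of E, holds 0.666 mM of J, which is 5.12 % of its charge.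

The data are simulated for an exercise, and the scatter is random.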